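**Strategy.** Ring A is the dimethoxylated ring (C1 bears the ethylene bridge, C3 and C5 the methoxy groups). The route rests on cutting the bond between C2 of ring A and the benzylic CH2 of the 4-hydroxybenzyl group, as the plant presumably does. Two features are exploited: this CH2 lies para to a phenolic OH, the signature of a p-quinone methide, and C2 is para to the C5 methoxy and ortho to the C3 methoxy, the most nucleophilic carbon present. The key step generates the quinone methide from 4-hydroxybenzyl alcohol and lets the unprotected bibenzyl capture it (Friedel–Crafts 1,6-addition), giving the target directly. The bibenzyl arises by one-pot hydroboration/B-alkyl Suzuki coupling.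

Key step: step 2

Remark: the target has no stereocentre and no other stereogenic element, so it is achiral; no enantioselective step is needed and the route gives the single compound drawn.

**Step 1**
Reactants: 1 3,5-dimethoxystyrene; 2 3-iodophenol
Product: 4 3-[2-(3,5-dimethoxyphenyl)ethyl]phenol, via B-alkyl-9-BBN borane 3 (not isolated)
Conditions: 1 (1.3 equiv), 9-BBN (0.5 M in THF, 1.3 equiv), THF, 0 °C → rt; then 3 M aq NaOH (3.5 equiv), 2 (1.0 equiv), Pd(dppf)Cl2·CH2Cl2 (3 mol%), 65 °C; aq NH4Cl work-up
Reagents that add atoms: none
Why: Anti-Markovnikov hydroboration of the styrene with 9-BBN should place boron on the terminal carbon, and the resulting B-alkyl borane should undergo B-alkyl Suzuki–Miyaura coupling with the aryl iodide under aqueous NaOH, which destroys residual B–H before the phenol is added and carries the phenol through as its phenoxide; no stereocentre is formed.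

**Step 2**
Reactants: 4 3-[2-(3,5-dimethoxyphenyl)ethyl]phenol; 5 4-hydroxybenzyl alcohol
Product: 7 gymconopin D, via p-quinone methide 6 (not isolated)
Conditions: 4 (1.5 equiv, excess recovered), 5 (1.0 equiv, added in portions), TsOH·H2O (5 mol%), HFIP, 0 °C → rt
Reagents that add atoms: none
Why: Acid in HFIP should ionise the benzylic alcohol 5 to p-quinone methide 6 (reacting in its O-protonated form, the 4-hydroxybenzyl cation), whose exocyclic CH2 is attacked by C2 of ring A of 4; loss of the C2 proton rearomatises ring A and the quinone methide ring returns to the phenol. The closest known reaction type is the Friedel–Crafts benzylation of electron-rich arenes with benzylic alcohols (1,6-addition of arenes to p-quinone methides), which is also the presumed biosynthetic origin of the 4-hydroxybenzyl group. No ring is closed and no stereocentre is formed. The step needs site selectivity: C2 and C6 of ring A are equivalent by symmetry and each is activated para by one methoxy and ortho by the other, C4 is flanked by two methoxy groups and should be sterically shielded, and the mono-oxygenated rings B and C should be about three orders of magnitude less nucleophilic. O-Alkylation of the phenols is reversible under the acidic conditions and should funnel to the C-benzylated product, while excess 4 and portionwise addition of 5 should hold back a second benzylation at C6 and self-condensation of 5.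

**Compound list**
1 | 3,5-dimethoxystyrene (1-ethenyl-3,5-dimethoxybenzene) | C=Cc1cc(OC)cc(OC)c1 | starting material
2 | 3-iodophenol | Oc1cccc(I)c1 | starting material
3 | B-[2-(3,5-dimethoxyphenyl)ethyl]-9-borabicyclo[3.3.1]nonane | COc1cc(CCB2C3CCCC2CCC3)cc(OC)c1 | intermediate
4 | 3-[2-(3,5-dimethoxyphenyl)ethyl]phenol (3'-hydroxy-3,5-dimethoxybibenzyl) | COc1cc(CCc2cccc(O)c2)cc(OC)c1 | intermediate
5 | 4-hydroxybenzyl alcohol | OCc1ccc(O)cc1 | starting material
6 | p-quinone methide (4-methylidenecyclohexa-2,5-dien-1-one) | C=C1C=CC(=O)C=C1 | intermediate
7 | gymconopin D (Gymcononopin D), 3-{2-[2-(4-hydroxybenzyl)-3,5-dimethoxyphenyl]ethyl}phenol | COc1cc(CCc2cccc(O)c2)c(Cc2ccc(O)cc2)c(OC)c1 | target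

**Total step count:** 2
**Longest linear sequence:** 2 steps (1 → 4 → 7)

**Steps most likely to fail** (the route has only two steps, so both are ranked)

1. Step 2 (highest risk). The process that may go wrong is loss of site control: attack at C4 between the two methoxy groups or on ring B, a second benzylation at C6, or self-condensation of the quinone methide precursor. The fallback sets out from 4 and returns to the route at 7; it makes the same C2–CH2 bond by an organometallic addition that fixes the site beforehand. O-Benzylation of 4 (BnBr, K2CO3, acetone, reflux) should give 1-[2-(3-benzyloxyphenyl)ethyl]-3,5-dimethoxybenzene F1. NBS (1.0 equiv, MeCN, 0 °C) should brominate the doubly activated ring A para to a methoxy group and give 1-[2-(3-benzyloxyphenyl)ethyl]-2-bromo-3,5-dimethoxybenzene F2. Bromine–lithium exchange (n-BuLi, THF, −78 °C) and addition to 4-(benzyloxy)benzaldehyde (O=Cc1ccc(OCc2ccccc2)cc1) should give the racemic diarylmethanol [4-(benzyloxyphenyl)]{2-[2-(3-benzyloxyphenyl)ethyl]-4,6-dimethoxyphenyl}methanol F3. Hydrogenolysis (H2, Pd/C, EtOAc/AcOH, cat. HCl) should then remove both benzyl ethers and the doubly benzylic hydroxyl in one operation and deliver 7.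

2. Step 1. The process that may go wrong is a stalled cross-coupling: slow transmetalation or protodeboronation of the alkylborane, or consumption of boron hydride by the free phenol. The fallback sets out from 1 and 2 and returns to the route at 4; it replaces the sp3–sp2 coupling by an sp2–sp2 coupling followed by reduction. Heck reaction of 1 with 2 (Pd(OAc)2, P(o-tol)3, Et3N, DMF, 100 °C) should give 3-[(E)-2-(3,5-dimethoxyphenyl)ethenyl]phenol F4. Hydrogenation (H2, 1 atm, Pd/C, EtOAc, rt) should then saturate the alkene and give 4.

**Further compounds**
F1 | step 2 | 1-[2-(3-benzyloxyphenyl)ethyl]-3,5-dimethoxybenzene | COc1cc(CCc2cccc(OCc3ccccc3)c2)cc(OC)c1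
F2 | step 2 | 1-[2-(3-benzyloxyphenyl)ethyl]-2-bromo-3,5-dimethoxybenzene | COc1cc(CCc2cccc(OCc3ccccc3)c2)c(Br)c(OC)c1
F3 | step 2 | rac-[4-(benzyloxy)phenyl]{2-[2-(3-benzyloxyphenyl)ethyl]-4,6-dimethoxyphenyl}methanol | COc1cc(CCc2cccc(OCc3ccccc3)c2)c(C(O)c2ccc(OCc3ccccc3)cc2)c(OC)c1
F4 | step 1 | 3-[(E)-2-(3,5-dimethoxyphenyl)ethenyl]phenol | COc1cc(/C=C/c2cccc(O)c2)cc(OC)c1
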